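A direct plan would buy both benzene rings: 2,4-dimethoxy-6-methylbenzoic acid A1 and 2-methoxy-6-methylbenzoic acid A2 would be lithiated at the methyl group and hexylated, giving 2-heptyl-4,6-dimethoxybenzoic acid A3 and, after O-alkylation of the carboxylate, 2,4,6-trimethylbenzyl 2-heptyl-6-methoxybenzoate A4.
A4 would be borylated at C4 with B2pin2 and [Ir(OMe)(cod)]2 to the boronate A5, coupled with A3 by Cu(OTf)2 under O2 to the protected depside A6, and freed by hydrogenolysis.
Weakest would be this union: an aryl C–O coupling of an in situ pinacol boronate with a di-ortho-substituted acid has no precedent, it would consume both finished halves at once, and protodeboronation, phenol formation and borylation of the mesityl methyl groups would compete.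
Second would be the two benzylic lithiations: a lithium amide would metalate an electron-rich toluate only in part and the anion would add to unreacted carboxylate, so each heptyl chain would cost material.
Third would be the esterification and hydrogenolysis at the ring A carboxyl, two operations that only mask the acid and add no complexity.
No ring would be made and the target has no stereocentre, so nothing would be left to chance except the late union, where all the risk would sit.

Plan of the new route
Ring A (the benzoic acid ring) and ring B (the acyl ring) are both 6-heptyl-β-resorcylate units: in each, the carboxyl carbon, C1 to C6, the oxygens on C4 and C6 and the heptyl group on C2 are a folded 3,5,7-trioxotetradecanoyl chain (chain C1 = carboxyl, C3 and C5 carbonyls = ring C6–O and C4–O, C7 = ring C2).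
The retrosynthesis cuts, in each ring, the C1–C2 bond (aldol condensation) and the C–O bond at the carboxyl carbon, so both rings come from one masked chain, the diketo-dioxinone 7.
Ring A arises first, by amine-induced aromatisation of 7 to its acetonide, which benzyl alcohol opens (step 3). Ring B arises last, on the C4 oxygen of ring A, from the acylketene of a second portion of 7, after the depside C–O bond is already in place (step 4). One threefold methylation and a hydrogenolysis finish the route.
The ester bond is made at an unhindered ketene carbon before the two ortho substituents of ring B exist, and the heptyl groups come in with octanoyl chloride. No union of two finished arenes and no benzylic lithiation occurs, and the benzyl group enters as the nucleophile that opens the ring A acetonide, not in a separate protection step.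

Key step: step 4

Remark: the target has no stereocentre, so no step needs stereocontrol; 1, 2, 5 and 8 are taken as commercial.

Step 1
Reactants: 1 2,2,6-trimethyl-4H-1,3-dioxin-4-one; 2 acetyl chloride
Product: 4 2,2-dimethyl-6-(2-oxopropyl)-4H-1,3-dioxin-4-one, via lithium dioxinone dienolate 3 (not isolated)
Conditions: 1 (2.0 equiv), LiN(SiMe3)2 (2.0 equiv), THF, −78 °C, 1 h; 2 (1.0 equiv), −78 °C, 2 h; aq NH4Cl
Reagents that add atoms: none
Why: Vinylogous deprotonation at the C6 methyl group gives the dienolate, which is C-acylated at its exocyclic carbon by the acid chloride (crossed Claisen-type acylation), the second equivalent of dienolate taking up the acidic proton of the product and so protecting it from a second acylation.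

Step 2
Reactants: 4 2,2-dimethyl-6-(2-oxopropyl)-4H-1,3-dioxin-4-one; 5 octanoyl chloride
Product: 7 6-(2,4-dioxoundecyl)-2,2-dimethyl-4H-1,3-dioxin-4-one, via keto-dioxinone dianion 6 (not isolated)
Conditions: 4 (2.0 equiv), LiN(iPr)2 (4.1 equiv), THF, −78 °C, 1 h; 5 (1.0 equiv), −78 to −40 °C; aq HCl to pH 3; excess 4 recovered
Reagents that add atoms: none
Why: Double deprotonation gives the dianion, whose last-formed terminal carbanion (the former methyl group) is the most nucleophilic site and is C-acylated by the acid chloride (dianion Claisen-type acylation, the usual entry to diketo-dioxinones), the excess dianion absorbing the proton of the new 1,3-diketone.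

Step 3
Reactants: 7 6-(2,4-dioxoundecyl)-2,2-dimethyl-4H-1,3-dioxin-4-one; 8 benzyl alcohol
Product: 10 benzyl 2-heptyl-4,6-dihydroxybenzoate, via benzodioxinone 9 (not isolated)
Conditions: Et3N (2 equiv), CH2Cl2, rt, 16 h; evaporate; 8 (5 equiv), Cs2CO3 (2.5 equiv), THF, 60 °C, 8 h; aq HCl (1 M) to pH 2
Reagents that add atoms: none
Why: Under Et3N the vinylogous enolate carbon C5 of the dioxinone adds to the heptyl ketone of the side chain and water is lost (aldol condensation–aromatisation, the known amine-induced conversion of diketo-dioxinones into acetonide-masked resorcylates), and benzyl alkoxide then opens the benzodioxinone at its carbonyl carbon with loss of acetone (carbonate-mediated transesterification of a resorcylate acetonide), so no ketene takes part in this step.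

Step 4
Reactants: 7 6-(2,4-dioxoundecyl)-2,2-dimethyl-4H-1,3-dioxin-4-one; 10 benzyl 2-heptyl-4,6-dihydroxybenzoate
Product: 13 benzyl 4-[(2-heptyl-4,6-dihydroxybenzoyl)oxy]-2-heptyl-6-hydroxybenzoate, via acylketene 11 (not isolated), via aryl triketo ester 12 (not isolated)
Conditions: 10 (1.5 equiv), PhMe (0.5 M), 110 °C; 7 (1.0 equiv) in PhMe added over 1 h, then 30 min; cool to 0 °C, dilute with CH2Cl2; Et3N (2 equiv), 0 °C to rt, 6 h; aq HCl (1 M) work-up; excess 10 recovered
Reagents that add atoms: none
Why: Proposed new method: thermal retro-[4+2] of 7 expels acetone and gives acylketene 11, whose unhindered sp carbon is attacked by the free C4 hydroxyl of 10 through the six-membered, proton-relaying transition state usual for acylketene additions, so that the depside acyl C–O bond exists (in 12) before ring B and its two ortho substituents do; under Et3N the C2 enolate of the chain then adds to the C7 ketone and water is lost by E1cB elimination to give aromatic ring B, which forms only after cooling, so its new hydroxyls never meet the ketene. The closest known reaction types are the dioxinone thermolysis–alcohol trapping–aldol aromatisation that gives alkyl resorcylates and the acetoacetylation of phenols with 2,2,6-trimethyl-4H-1,3-dioxin-4-one, which have not been combined on a phenol to give an aryl resorcylate. Ring B closes by a 6-(enolendo)-exo-trig aldol addition that forms the C1'–C2' bond, followed by dehydration and enolisation of the two remaining ring ketones to the C4' and C6' hydroxyls. No stereocentre remains, since the aldol carbinol carbon becomes an arene carbon. Three selectivities are needed: acylation at the C4 hydroxyl and not the C6 hydroxyl of 10, secured because the C6 hydroxyl is hydrogen-bonded to and shielded by the benzyl ester carbonyl and 10 is in excess; bimolecular capture of 11 and not its unimolecular closure to a 4-hydroxy-2-pyranone, favoured by the high phenol concentration and slow addition of 7; and aldol closure (C2 to C7) and not Claisen closure (C6 to C1 with loss of the aryloxide), favoured by a weak amine base in an aprotic solvent, under which the ketone is the better electrophile and no polyanion forms.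

Step 5
Reactants: 13 benzyl 4-[(2-heptyl-4,6-dihydroxybenzoyl)oxy]-2-heptyl-6-hydroxybenzoate
Product: 14 benzyl 4-[(2-heptyl-4,6-dimethoxybenzoyl)oxy]-2-heptyl-6-methoxybenzoate
Conditions: MeI (10 equiv), K2CO3 (6 equiv, dried), acetone, 56 °C (sealed), 16 h
Reagents that add atoms: iodomethane, CI
Why: Williamson O-methylation of the three phenols, the classical permethylation of hydroxy depsides, in which dry carbonate in acetone offers no nucleophile able to attack the di-ortho-substituted aryl ester and excess MeI with heating also methylates the two hydrogen-bonded hydroxyls.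

Step 6
Reactants: 14 benzyl 4-[(2-heptyl-4,6-dimethoxybenzoyl)oxy]-2-heptyl-6-methoxybenzoate
Product: 15 4-[(2-heptyl-4,6-dimethoxybenzoyl)oxy]-2-heptyl-6-methoxybenzoic acid (target)
Conditions: H2 (1 atm), Pd/C (10 wt %), EtOAc, rt
Reagents that add atoms: none
Why: Hydrogenolysis of the benzyl ester under neutral conditions, which leaves the aryl ester, the methyl ethers and the alkyl chains untouched and avoids acid- or base-induced depside cleavage and decarboxylation.

Compound list
1 | 2,2,6-trimethyl-4H-1,3-dioxin-4-one | CC1=CC(=O)OC(C)(C)O1 | starting material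
2 | acetyl chloride | CC(Cl)=O | starting material
3 | lithium dioxinone dienolate (lithium 2,2-dimethyl-6-methylidene-6H-1,3-dioxin-4-olate) | [Li+].C=C1C=C([O-])OC(C)(C)O1 | intermediate
4 | 2,2-dimethyl-6-(2-oxopropyl)-4H-1,3-dioxin-4-one | CC(=O)CC1=CC(=O)OC(C)(C)O1 | intermediate
5 | octanoyl chloride | CCCCCCCC(Cl)=O | starting material
6 | keto-dioxinone dianion (dilithium salt of 4, deprotonated at both carbons flanking the ketone) | [Li+].[Li+].C=C([O-])C=C1C=C([O-])OC(C)(C)O1 | intermediate
7 | 6-(2,4-dioxoundecyl)-2,2-dimethyl-4H-1,3-dioxin-4-one | CCCCCCCC(=O)CC(=O)CC1=CC(=O)OC(C)(C)O1 | intermediate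
8 | benzyl alcohol | OCc1ccccc1 | starting material
9 | benzodioxinone (5-heptyl-7-hydroxy-2,2-dimethyl-4H-1,3-benzodioxin-4-one) | CCCCCCCc1cc(O)cc2OC(C)(C)OC(=O)c12 | intermediate
10 | benzyl 2-heptyl-4,6-dihydroxybenzoate | CCCCCCCc1cc(O)cc(O)c1C(=O)OCc1ccccc1 | intermediate
11 | acylketene (3,5,7-trioxotetradec-1-en-1-one) | CCCCCCCC(=O)CC(=O)CC(=O)C=C=O | intermediate
12 | aryl triketo ester (benzyl 2-heptyl-6-hydroxy-4-[(3,5,7-trioxotetradecanoyl)oxy]benzoate) | CCCCCCCC(=O)CC(=O)CC(=O)CC(=O)Oc1cc(O)c(C(=O)OCc2ccccc2)c(CCCCCCC)c1 | intermediate
13 | benzyl 4-[(2-heptyl-4,6-dihydroxybenzoyl)oxy]-2-heptyl-6-hydroxybenzoate | CCCCCCCc1cc(OC(=O)c2c(CCCCCCC)cc(O)cc2O)cc(O)c1C(=O)OCc1ccccc1 | intermediate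
14 | benzyl 4-[(2-heptyl-4,6-dimethoxybenzoyl)oxy]-2-heptyl-6-methoxybenzoate | CCCCCCCc1cc(OC(=O)c2c(CCCCCCC)cc(OC)cc2OC)cc(OC)c1C(=O)OCc1ccccc1 | intermediate
15 | 4-[(2-heptyl-4,6-dimethoxybenzoyl)oxy]-2-heptyl-6-methoxybenzoic acid | CCCCCCCc1cc(OC(=O)c2c(CCCCCCC)cc(OC)cc2OC)cc(OC)c1C(=O)O | target

Total step count: 6. Longest linear sequence: 6 steps (1 → 4 → 7 → 10 → 13 → 14 → 15; compound 7 enters in steps 3 and 4).

Steps most likely to fail

Step 4 (proposed new method). The phenol may capture the acylketene too slowly, so that the ketene lactonises to a pyranone. The aryl triketo ester may also close by Claisen condensation with loss of the aryloxide, or fragment back to ketene and phenoxide under base. The fallback uses the classical depside esterification; it sets out from 10 and returns at 14. One portion of 10 would be methylated at both hydroxyls (MeI, K2CO3, acetone, 56 °C) to benzyl 2-heptyl-4,6-dimethoxybenzoate F1 and hydrogenolysed (H2, Pd/C, EtOAc) to 2-heptyl-4,6-dimethoxybenzoic acid F2. F2 would be condensed with a second portion of 10 at its free C4 hydroxyl through the mixed trifluoroacetic anhydride ((CF3CO)2O, PhMe, rt) to benzyl 4-[(2-heptyl-4,6-dimethoxybenzoyl)oxy]-2-heptyl-6-hydroxybenzoate F3. The one remaining hydroxyl of F3 would be methylated under the conditions of step 5 to give 14.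

Step 5. The depside ester may be cleaved or transferred by phenoxide under the basic conditions, or the two hydrogen-bonded hydroxyls may be methylated incompletely. The fallback methylates no phenol once the depside bond exists; it sets out from 10 and returns at 14. 10 would be allylated at the free C4 hydroxyl (allyl bromide, K2CO3, acetone, rt) to benzyl 4-(allyloxy)-2-heptyl-6-hydroxybenzoate F4. F4 would be methylated at the hydrogen-bonded hydroxyl (MeI, K2CO3, DMF, 50 °C) to benzyl 4-(allyloxy)-2-heptyl-6-methoxybenzoate F5 and deallylated (Pd(PPh3)4, zerovalent palladium, morpholine, THF) to benzyl 2-heptyl-4-hydroxy-6-methoxybenzoate F6. F6 would then be esterified with 2-heptyl-4,6-dimethoxybenzoic acid F2 (made as in the fallback to step 4) through the mixed trifluoroacetic anhydride to give 14 directly.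

Step 2. Proton transfer from the product to the dianion may stop the conversion, and O-acylation or double acylation may compete. The fallback replaces the dianion by a soft enolisation; it sets out from 1 (through dienolate 3) and returns at 7. Dienolate 3 would be C-acylated with allyl 3-chloro-3-oxopropanoate to allyl 4-(2,2-dimethyl-4-oxo-4H-1,3-dioxin-6-yl)-3-oxobutanoate F7. The doubly activated methylene of F7 would be C-acylated with 5 under MgCl2 and pyridine (CH2Cl2, 0 °C) to allyl 4-(2,2-dimethyl-4-oxo-4H-1,3-dioxin-6-yl)-2-octanoyl-3-oxobutanoate F8. Pd(PPh3)4 (zerovalent palladium) and morpholine would then remove the allyl group and the carboxyl group to give 7.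

Further compounds
F1 | step 4 | benzyl 2-heptyl-4,6-dimethoxybenzoate | CCCCCCCc1cc(OC)cc(OC)c1C(=O)OCc1ccccc1
F2 | step 4 | 2-heptyl-4,6-dimethoxybenzoic acid | CCCCCCCc1cc(OC)cc(OC)c1C(=O)O
F3 | step 4 | benzyl 4-[(2-heptyl-4,6-dimethoxybenzoyl)oxy]-2-heptyl-6-hydroxybenzoate | CCCCCCCc1cc(OC(=O)c2c(CCCCCCC)cc(OC)cc2OC)cc(O)c1C(=O)OCc1ccccc1
F4 | step 5 | benzyl 4-(allyloxy)-2-heptyl-6-hydroxybenzoate | CCCCCCCc1cc(OCC=C)cc(O)c1C(=O)OCc1ccccc1
F5 | step 5 | benzyl 4-(allyloxy)-2-heptyl-6-methoxybenzoate | CCCCCCCc1cc(OCC=C)cc(OC)c1C(=O)OCc1ccccc1
F6 | step 5 | benzyl 2-heptyl-4-hydroxy-6-methoxybenzoate | CCCCCCCc1cc(O)cc(OC)c1C(=O)OCc1ccccc1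
F7 | step 2 | allyl 4-(2,2-dimethyl-4-oxo-4H-1,3-dioxin-6-yl)-3-oxobutanoate | C=CCOC(=O)CC(=O)CC1=CC(=O)OC(C)(C)O1
F8 | step 2 | allyl 4-(2,2-dimethyl-4-oxo-4H-1,3-dioxin-6-yl)-2-octanoyl-3-oxobutanoate | C=CCOC(=O)C(C(=O)CCCCCCC)C(=O)CC1=CC(=O)OC(C)(C)O1
A1 | direct plan | 2,4-dimethoxy-6-methylbenzoic acid | Cc1cc(OC)cc(OC)c1C(=O)O
A2 | direct plan | 2-methoxy-6-methylbenzoic acid | Cc1cccc(OC)c1C(=O)O
A3 | direct plan | 2-heptyl-4,6-dimethoxybenzoic acid | CCCCCCCc1cc(OC)cc(OC)c1C(=O)O
A4 | direct plan | 2,4,6-trimethylbenzyl 2-heptyl-6-methoxybenzoate | CCCCCCCc1cccc(OC)c1C(=O)OCc1c(C)cc(C)cc1C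
A5 | direct plan | 2,4,6-trimethylbenzyl 2-heptyl-6-methoxy-4-(4,4,5,5-tetramethyl-1,3,2-dioxaborolan-2-yl)benzoate | CCCCCCCc1cc(B2OC(C)(C)C(C)(C)O2)cc(OC)c1C(=O)OCc1c(C)cc(C)cc1C
A6 | direct plan | 2,4,6-trimethylbenzyl 4-[(2-heptyl-4,6-dimethoxybenzoyl)oxy]-2-heptyl-6-methoxybenzoate | CCCCCCCc1cc(OC(=O)c2c(CCCCCCC)cc(OC)cc2OC)cc(OC)c1C(=O)OCc1c(C)cc(C)cc1C
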